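A direct plan would build ring B first as the silyloxy enone A1 and would add a vinyl group at C9 and a silyl-bearing allylic iodide at C10 in one conjugate addition–alkylation to give the ketone A2. It would then close ring A by aldol condensation to the bicyclic enone A3, finish C4 by reductive methylation, join the side chain at C12–C13 and add C17 last at the C8 ketone A4.
Its weakest steps would be:
- the enolate alkylation that creates quaternary C10, which would need face selectivity next to the vinyl group without O-alkylation or enolate equilibration;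
- the thiomethylation and dissolving-metal methylation, two steps for one methyl group with a risk of over-reduction;
- the late methoxymethylenation of a hindered, enolisable ketone beside C9, after steps that only shuttle oxidation level and protection at C8.

The route rests on cutting C5–C10 and C8–C9 at once, which turns the decalin into the acyclic trienal 15. It exploits that ring B carries one-carbon branches on adjacent C8 and C9 beside the methyl-bearing C10, the pattern of an E,E-diene terminus and a β-methyl enal, while C1–C4 of ring A can act as tether. One intramolecular Diels–Alder reaction closes both rings and sets C5, C9, C10 and, provisionally, C8 relative to C3, which comes from an asymmetric aldol reaction together with the gem-dimethyl group. No enolate alkylation creates C10, no methyl group is added to a ring, and C17 is present from the start and is only oxidised and equilibrated.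

Key step: step 10

Numbering: labdane numbers are used throughout (C3 carbinol, C4 with the gem-dimethyl group, C10 with the angular methyl C20, C8 with C17, C9 with the chain C11–C16).
Remark: the N-tosyl-L-valine-derived oxazaborolidinone is assumed to expose the Si face of aldehyde 4, which gives the 3R aldol 6; the D-valine-derived promoter would serve if the sense were the opposite.

Step 1
Reactants: 1 pent-4-yn-1-ol
Product: 3 (4E)-5-iodo-4-methylpent-4-en-1-ol, via alkenylalane 2 (not isolated)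
Conditions: Me3Al (3 equiv), Cp2ZrCl2 (0.25 equiv), CH2Cl2, 0 to 25 °C; then I2, THF, −30 to 0 °C
Reagents that add atoms: trimethylaluminium, C[Al](C)C; iodine, II
Why: Zirconium-catalysed carboalumination of a terminal alkyne (Negishi carboalumination) adds methyl and aluminium syn with methyl on the inner carbon, and iodinolysis of the C–Al bond with retention gives the E alkenyl iodide that holds C9, C10 and C20.

Step 2
Reactants: 3 (4E)-5-iodo-4-methylpent-4-en-1-ol
Product: 4 (4E)-5-iodo-4-methylpent-4-enal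
Conditions: TEMPO (cat.), PhI(OAc)2, CH2Cl2, 25 °C
Reagents that add atoms: none
Why: TEMPO-catalysed oxidation of a primary alcohol stops at the aldehyde and leaves the alkenyl iodide alone.

Step 3
Reactants: 4 (4E)-5-iodo-4-methylpent-4-enal, 5 1-methoxy-2-methyl-1-[(trimethylsilyl)oxy]prop-1-ene
Product: 6 methyl (3R,6E)-3-hydroxy-7-iodo-2,2,6-trimethylhept-6-enoate
Conditions: N-tosyl-L-valine (1 equiv), BH3·THF (1 equiv), CH2Cl2, 25 °C; then 4 and 5, −78 °C; aqueous acidic work-up
Reagents that add atoms: none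
Why: In this oxazaborolidinone-promoted asymmetric Mukaiyama aldol reaction the chiral boron Lewis acid binds the aldehyde and leaves one carbonyl face open to the isobutyrate silyl ketene acetal, which sets C3 (3R) and brings in C4 with both methyl groups and C5.

Step 4
Reactants: 6 methyl (3R,6E)-3-hydroxy-7-iodo-2,2,6-trimethylhept-6-enoate
Product: 7 methyl (3R,6E)-3-[(tert-butyldimethylsilyl)oxy]-7-iodo-2,2,6-trimethylhept-6-enoate
Conditions: t-BuMe2SiOTf, 2,6-lutidine, CH2Cl2, −78 to 0 °C
Reagents that add atoms: tert-butyldimethylsilyl trifluoromethanesulfonate, CC(C)(C)[Si](C)(C)OS(=O)(=O)C(F)(F)F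
Why: Silyl ether formation at a hindered secondary alcohol with a silyl triflate and a hindered pyridine base gives a group that should last through the hydride, organolithium and Lewis acid steps.

Step 5
Reactants: 7 methyl (3R,6E)-3-[(tert-butyldimethylsilyl)oxy]-7-iodo-2,2,6-trimethylhept-6-enoate
Product: 9 (3R,6E)-3-[(tert-butyldimethylsilyl)oxy]-7-iodo-2,2,6-trimethylhept-6-enal, via primary alcohol 8 (not isolated)
Conditions: i-Bu2AlH, CH2Cl2, −78 to 0 °C, aqueous potassium sodium tartrate work-up; then Dess–Martin periodinane, NaHCO3, CH2Cl2, 25 °C on the crude alcohol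
Reagents that add atoms: none
Why: Hydride reduction of the neopentyl ester followed by Dess–Martin oxidation gives an aldehyde without α-hydrogen, which can neither epimerise nor eliminate the β-silyloxy group.

Step 6
Reactants: 9 (3R,6E)-3-[(tert-butyldimethylsilyl)oxy]-7-iodo-2,2,6-trimethylhept-6-enal, 10 ethyl (2E)-4-(diethoxyphosphoryl)but-2-enoate
Product: 11 ethyl (2E,4E,7R,10E)-7-[(tert-butyldimethylsilyl)oxy]-11-iodo-6,6,10-trimethylundeca-2,4,10-trienoate
Conditions: 10, LiN(SiMe3)2, THF, −78 °C; then 9, −78 to 0 °C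
Reagents that add atoms: none
Why: Vinylogous Horner–Wadsworth–Emmons olefination with the stabilised phosphonocrotonate anion is E-selective at the new C5=C6 bond and brings in the E C7=C8 bond and C17.

Step 7
Reactants: 11 ethyl (2E,4E,7R,10E)-7-[(tert-butyldimethylsilyl)oxy]-11-iodo-6,6,10-trimethylundeca-2,4,10-trienoate
Product: 12 (2E,4E,7R,10E)-7-[(tert-butyldimethylsilyl)oxy]-11-iodo-6,6,10-trimethylundeca-2,4,10-trien-1-ol
Conditions: i-Bu2AlH, CH2Cl2, −78 °C
Reagents that add atoms: none
Why: 1,2-Reduction of a conjugated ester with i-Bu2AlH gives the dienol and leaves the alkenyl iodide and the silyl ether.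

Step 8
Reactants: 12 (2E,4E,7R,10E)-7-[(tert-butyldimethylsilyl)oxy]-11-iodo-6,6,10-trimethylundeca-2,4,10-trien-1-ol
Product: 13 tert-butyl{[(2E,4E,7R,10E)-7-[(tert-butyldimethylsilyl)oxy]-11-iodo-6,6,10-trimethylundeca-2,4,10-trien-1-yl]oxy}dimethylsilane
Conditions: t-BuMe2SiCl, imidazole, DMF, 25 °C
Reagents that add atoms: tert-butyldimethylsilyl chloride, CC(C)(C)[Si](C)(C)Cl
Why: Standard silyl ether formation at a primary alcohol keeps C17 masked as CH2O through the organolithium and Lewis acid steps and makes the diene electron-rich enough for the cycloaddition.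

Step 9
Reactants: 13 tert-butyl{[(2E,4E,7R,10E)-7-[(tert-butyldimethylsilyl)oxy]-11-iodo-6,6,10-trimethylundeca-2,4,10-trien-1-yl]oxy}dimethylsilane
Product: 15 (2E,6R,8E,10E)-6,12-bis[(tert-butyldimethylsilyl)oxy]-3,7,7-trimethyldodeca-2,8,10-trienal, via alkenyllithium 14 (not isolated)
Conditions: t-BuLi (2.1 equiv), Et2O, −78 °C; then DMF, −78 to 0 °C
Reagents that add atoms: N,N-dimethylformamide, CN(C)C=O
Why: Iodine–lithium exchange at an alkenyl iodide is fast at −78 °C and keeps the alkene geometry, and formylation of the alkenyllithium with DMF gives the E enal with C11 in place.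

Step 10
Reactants: 15 (2E,6R,8E,10E)-6,12-bis[(tert-butyldimethylsilyl)oxy]-3,7,7-trimethyldodeca-2,8,10-trienal
Product: 16 (1R,2R,4aS,6R,8aR)-6-[(tert-butyldimethylsilyl)oxy]-2-{[(tert-butyldimethylsilyl)oxy]methyl}-5,5,8a-trimethyl-1,2,4a,5,6,7,8,8a-octahydronaphthalene-1-carbaldehyde
Conditions: Me2AlCl (1.5 equiv), CH2Cl2, −78 to −20 °C
Reagents that add atoms: none
Why: Me2AlCl binds the formyl oxygen and lowers the LUMO of the β,β-disubstituted enal, which then adds across the E,E-diene in a concerted but asynchronous [4+2] cycloaddition that forms C8–C9 and C5–C10. The closest known reaction type is the Lewis acid-promoted intramolecular Diels–Alder reaction of (2E,8E,10E)-trienals and trienoates to trans-fused octalins, including cases in which a methyl group on the inner dienophile carbon becomes an angular methyl group. Ring B is closed as the cycloaddition ring and ring A at the same time by the four-carbon tether C1–C4, which folds into a chair. C9 and C10 follow from the E geometry of the enal (C11 cis to C20), the trans fusion at C5/C10 from the endo position of the aluminium-bound formyl group with the tether exo, C8 from the E geometry of C7=C8 (C17 cis to C11 and axial, corrected in step 16), and the absolute sense of all four from C3, whose silyloxy group takes the equatorial site of the chair. The step needs endo over exo addition and one diene face: Lewis acid complexation and the C10 methyl group, which disfavours the cis-fused transition state, should secure the first, the equatorial preference of the bulky silyloxy group the second, and the gem-dimethyl group at C4 favours the folded reactive conformer.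

Step 11
Reactants: 16 (1R,2R,4aS,6R,8aR)-6-[(tert-butyldimethylsilyl)oxy]-2-{[(tert-butyldimethylsilyl)oxy]methyl}-5,5,8a-trimethyl-1,2,4a,5,6,7,8,8a-octahydronaphthalene-1-carbaldehyde
Product: 17 (1R,2R,4aS,6R,8aR)-6-[(tert-butyldimethylsilyl)oxy]-2-{[(tert-butyldimethylsilyl)oxy]methyl}-5,5,8a-trimethyldecahydronaphthalene-1-carbaldehyde
Conditions: H2 (1 atm), 10% Pd/C, EtOAc, 25 °C
Reagents that add atoms: none
Why: Heterogeneous catalytic hydrogenation saturates the cis-disubstituted C6=C7 bond, creates no stereocentre and leaves the aldehyde and the silyl ethers.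

Step 12
Reactants: 17 (1R,2R,4aS,6R,8aR)-6-[(tert-butyldimethylsilyl)oxy]-2-{[(tert-butyldimethylsilyl)oxy]methyl}-5,5,8a-trimethyldecahydronaphthalene-1-carbaldehyde
Product: 18 tert-butyl({(1R,2R,4aS,6R,8aS)-6-[(tert-butyldimethylsilyl)oxy]-1-ethenyl-5,5,8a-trimethyldecahydronaphthalen-2-yl}methoxy)dimethylsilane
Conditions: Ph3PCH3Br, KN(SiMe3)2, THF, 0 °C; then 17, 0 to 25 °C
Reagents that add atoms: methyltriphenylphosphonium bromide, C[P+](c1ccccc1)(c1ccccc1)c1ccccc1.[Br-]
Why: Wittig methylenation with the non-stabilised ylide turns the hindered formyl group into the vinyl group C11=C12, and C9 keeps its equatorial substituent, the stable arrangement.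

Step 13
Reactants: 19 methyl but-2-ynoate
Product: 20 methyl (2Z)-3-iodobut-2-enoate
Conditions: NaI, AcOH, 110 °C
Reagents that add atoms: sodium iodide, [Na+].[I-]
Why: Hydroiodination of an ynoate with NaI in acetic acid is an anti addition with iodide at the β-carbon, which gives the Z β-iodoenoate.

Step 14
Reactants: 18 tert-butyl({(1R,2R,4aS,6R,8aS)-6-[(tert-butyldimethylsilyl)oxy]-1-ethenyl-5,5,8a-trimethyldecahydronaphthalen-2-yl}methoxy)dimethylsilane, 20 methyl (2Z)-3-iodobut-2-enoate
Product: 22 methyl (2Z)-5-[(1R,2R,4aS,6R,8aS)-6-[(tert-butyldimethylsilyl)oxy]-2-{[(tert-butyldimethylsilyl)oxy]methyl}-5,5,8a-trimethyldecahydronaphthalen-1-yl]-3-methylpent-2-enoate, via B-alkyl-9-BBN adduct 21 (not isolated)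
Conditions: 9-BBN, THF, 25 to 40 °C; then 20, PdCl2(dppf) (cat.), AsPh3 (cat.), Cs2CO3, DMF/H2O, 25 to 50 °C
Reagents that add atoms: none
Why: Anti-Markovnikov hydroboration of the only alkene and B-alkyl Suzuki–Miyaura coupling form C12–C13, and oxidative addition and reductive elimination at zerovalent palladium keep the Z geometry of the iodoenoate.

Step 15
Reactants: 22 methyl (2Z)-5-[(1R,2R,4aS,6R,8aS)-6-[(tert-butyldimethylsilyl)oxy]-2-{[(tert-butyldimethylsilyl)oxy]methyl}-5,5,8a-trimethyldecahydronaphthalen-1-yl]-3-methylpent-2-enoate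
Product: 23 methyl (2Z)-5-[(1R,2R,4aS,6R,8aS)-6-hydroxy-2-(hydroxymethyl)-5,5,8a-trimethyldecahydronaphthalen-1-yl]-3-methylpent-2-enoate
Conditions: 48% aq. HF, MeCN/THF, 25 °C
Reagents that add atoms: none
Why: Acidic fluoride desilylation cleaves the primary and the hindered secondary silyl ether while the methyl ester and the trisubstituted enoate are inert.

Step 16
Reactants: 23 methyl (2Z)-5-[(1R,2R,4aS,6R,8aS)-6-hydroxy-2-(hydroxymethyl)-5,5,8a-trimethyldecahydronaphthalen-1-yl]-3-methylpent-2-enoate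
Product: 25 methyl (2Z)-5-[(1R,2S,4aS,6R,8aS)-2-formyl-6-hydroxy-5,5,8a-trimethyldecahydronaphthalen-1-yl]-3-methylpent-2-enoate, via axial aldehyde 24 (not isolated)
Conditions: TEMPO (cat.), PhI(OAc)2, CH2Cl2, 25 °C; then K2CO3, MeOH, 25 °C
Reagents that add atoms: none
Why: TEMPO-catalysed oxidation takes the primary alcohol in preference to the hindered secondary C3 carbinol and stops at the aldehyde, and carbonate in methanol then equilibrates C8 through the enol so that the formyl group leaves the axial position syn to the C10 methyl group for the equatorial one trans to the C9 chain (thermodynamic control).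

**Compound list**

1 | pent-4-yn-1-ol | C#CCCCO | starting material
2 | dimethyl{(1E)-5-[(dimethylalumanyl)oxy]-2-methylpent-1-en-1-yl}alumane (alkenylalane) | C[Al](C)/C=C(\C)CCCO[Al](C)C | intermediate
3 | (4E)-5-iodo-4-methylpent-4-en-1-ol | OCCC/C(C)=C/I | intermediate
4 | (4E)-5-iodo-4-methylpent-4-enal | O=CCC/C(C)=C/I | intermediate
5 | 1-methoxy-2-methyl-1-[(trimethylsilyl)oxy]prop-1-ene | COC(O[Si](C)(C)C)=C(C)C | starting material
6 | methyl (3R,6E)-3-hydroxy-7-iodo-2,2,6-trimethylhept-6-enoate | COC(=O)C(C)(C)[C@H](O)CC/C(C)=C/I | intermediate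
7 | methyl (3R,6E)-3-[(tert-butyldimethylsilyl)oxy]-7-iodo-2,2,6-trimethylhept-6-enoate | COC(=O)C(C)(C)[C@H](O[Si](C)(C)C(C)(C)C)CC/C(C)=C/I | intermediate
8 | (3R,6E)-3-[(tert-butyldimethylsilyl)oxy]-7-iodo-2,2,6-trimethylhept-6-en-1-ol | OCC(C)(C)[C@H](O[Si](C)(C)C(C)(C)C)CC/C(C)=C/I | intermediate
9 | (3R,6E)-3-[(tert-butyldimethylsilyl)oxy]-7-iodo-2,2,6-trimethylhept-6-enal | O=CC(C)(C)[C@H](O[Si](C)(C)C(C)(C)C)CC/C(C)=C/I | intermediate
10 | ethyl (2E)-4-(diethoxyphosphoryl)but-2-enoate (triethyl 4-phosphonocrotonate) | CCOC(=O)/C=C/CP(=O)(OCC)OCC | starting material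
11 | ethyl (2E,4E,7R,10E)-7-[(tert-butyldimethylsilyl)oxy]-11-iodo-6,6,10-trimethylundeca-2,4,10-trienoate | CCOC(=O)/C=C/C=C/C(C)(C)[C@H](O[Si](C)(C)C(C)(C)C)CC/C(C)=C/I | intermediate
12 | (2E,4E,7R,10E)-7-[(tert-butyldimethylsilyl)oxy]-11-iodo-6,6,10-trimethylundeca-2,4,10-trien-1-ol | OC/C=C/C=C/C(C)(C)[C@H](O[Si](C)(C)C(C)(C)C)CC/C(C)=C/I | intermediate
13 | tert-butyl{[(2E,4E,7R,10E)-7-[(tert-butyldimethylsilyl)oxy]-11-iodo-6,6,10-trimethylundeca-2,4,10-trien-1-yl]oxy}dimethylsilane | CC(C)(C)[Si](C)(C)OC/C=C/C=C/C(C)(C)[C@H](O[Si](C)(C)C(C)(C)C)CC/C(C)=C/I | intermediate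
14 | alkenyllithium from 13 (lithium in place of iodine, E geometry kept) | CC(C)(C)[Si](C)(C)OC/C=C/C=C/C(C)(C)[C@H](O[Si](C)(C)C(C)(C)C)CC/C(C)=C/[Li] | intermediate
15 | (2E,6R,8E,10E)-6,12-bis[(tert-butyldimethylsilyl)oxy]-3,7,7-trimethyldodeca-2,8,10-trienal | CC(C)(C)[Si](C)(C)OC/C=C/C=C/C(C)(C)[C@H](O[Si](C)(C)C(C)(C)C)CC/C(C)=C/C=O | intermediate
16 | (1R,2R,4aS,6R,8aR)-6-[(tert-butyldimethylsilyl)oxy]-2-{[(tert-butyldimethylsilyl)oxy]methyl}-5,5,8a-trimethyl-1,2,4a,5,6,7,8,8a-octahydronaphthalene-1-carbaldehyde (trans-fused; formyl group cis to the angular methyl group and to the CH2OSi group) | O=C[C@@H]1[C@H](CO[Si](C)(C)C(C)(C)C)C=C[C@@H]2C(C)(C)[C@H](O[Si](C)(C)C(C)(C)C)CC[C@@]12C | intermediate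
17 | (1R,2R,4aS,6R,8aR)-6-[(tert-butyldimethylsilyl)oxy]-2-{[(tert-butyldimethylsilyl)oxy]methyl}-5,5,8a-trimethyldecahydronaphthalene-1-carbaldehyde | O=C[C@@H]1[C@H](CO[Si](C)(C)C(C)(C)C)CC[C@@H]2C(C)(C)[C@H](O[Si](C)(C)C(C)(C)C)CC[C@@]12C | intermediate
18 | tert-butyl({(1R,2R,4aS,6R,8aS)-6-[(tert-butyldimethylsilyl)oxy]-1-ethenyl-5,5,8a-trimethyldecahydronaphthalen-2-yl}methoxy)dimethylsilane | C=C[C@@H]1[C@H](CO[Si](C)(C)C(C)(C)C)CC[C@@H]2C(C)(C)[C@H](O[Si](C)(C)C(C)(C)C)CC[C@@]12C | intermediate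
19 | methyl but-2-ynoate | CC#CC(=O)OC | starting material
20 | methyl (2Z)-3-iodobut-2-enoate | COC(=O)/C=C(/C)I | intermediate
21 | B-alkyl-9-BBN adduct of 18 (boron on C12, the terminal carbon of the former vinyl group) | C1CCC2CCCC1B2CC[C@@H]1[C@H](CO[Si](C)(C)C(C)(C)C)CC[C@@H]2C(C)(C)[C@H](O[Si](C)(C)C(C)(C)C)CC[C@@]12C | intermediate
22 | methyl (2Z)-5-[(1R,2R,4aS,6R,8aS)-6-[(tert-butyldimethylsilyl)oxy]-2-{[(tert-butyldimethylsilyl)oxy]methyl}-5,5,8a-trimethyldecahydronaphthalen-1-yl]-3-methylpent-2-enoate | COC(=O)/C=C(/C)CC[C@@H]1[C@H](CO[Si](C)(C)C(C)(C)C)CC[C@@H]2C(C)(C)[C@H](O[Si](C)(C)C(C)(C)C)CC[C@@]12C | intermediate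
23 | methyl (2Z)-5-[(1R,2R,4aS,6R,8aS)-6-hydroxy-2-(hydroxymethyl)-5,5,8a-trimethyldecahydronaphthalen-1-yl]-3-methylpent-2-enoate | COC(=O)/C=C(/C)CC[C@@H]1[C@H](CO)CC[C@@H]2C(C)(C)[C@H](O)CC[C@@]12C | intermediate
24 | methyl (2Z)-5-[(1R,2R,4aS,6R,8aS)-2-formyl-6-hydroxy-5,5,8a-trimethyldecahydronaphthalen-1-yl]-3-methylpent-2-enoate (axial formyl group, C8 epimer of the target) | COC(=O)/C=C(/C)CC[C@@H]1[C@H](C=O)CC[C@@H]2C(C)(C)[C@H](O)CC[C@@]12C | intermediate
25 | methyl (2Z)-5-[(1R,2S,4aS,6R,8aS)-2-formyl-6-hydroxy-5,5,8a-trimethyldecahydronaphthalen-1-yl]-3-methylpent-2-enoate (CNP0188570.1) | COC(=O)/C=C(/C)CC[C@@H]1[C@@H](C=O)CC[C@@H]2C(C)(C)[C@H](O)CC[C@@]12C | target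

Total step count: 16. Longest linear sequence: 15 (steps 1 to 12 and 14 to 16; step 13 makes the coupling partner).

Steps most likely to fail:

1. Step 10. The cycloaddition could be too slow at temperatures that the allylic silyl ether tolerates, or the C3 silyloxy group could bias the diene face too weakly, so that exo (cis-fused) or face-isomeric adducts would form alongside. The fallback would move stereocontrol to an oxazolidinone auxiliary. Setting out from 15, chlorite oxidation (NaClO2, NaH2PO4, 2-methylbut-2-ene) would give the trienoic acid F1. Acylation of lithiated (4R)-4-benzyl-1,3-oxazolidin-2-one through the pivaloyl mixed anhydride would give the N-trienoyl oxazolidinone F2. Me2AlCl (1.4 equiv, CH2Cl2, −30 °C) would then form the chelated, cationic and more reactive dienophile, whose benzyl group should leave only the wanted face of C9=C10 open, and give the cycloadduct imide F3. LiBH4 would release the auxiliary as the primary alcohol F4, and Dess–Martin oxidation would come back to the route at 16.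

2. Step 9. Carbolithiation of the conjugated diene or deprotonation beside the allylic silyl ether could compete with iodine–lithium exchange, and part of the E geometry could be lost. The fallback would avoid the organolithium. From 13, carbonylation (Pd(OAc)2, PPh3, CO 1 atm, MeOH, Et3N, DMF, 60 °C) would give the methyl trienoate F5, i-Bu2AlH would reduce it to the allylic alcohol F6, and MnO2 would oxidise this to 15, where the route is rejoined.

3. Step 16. The axial, neopentyl-like CH2OH could be oxidised so slowly that oxidation at C3 would start to compete, or epimerisation at C8 could stop short. The fallback would separate the two hydroxyl groups in time. From 22, PPTS in methanol would cleave only the primary silyl ether and give the mono-alcohol F7. Dess–Martin oxidation would give the axial aldehyde F8 with C3 still silylated, DBU in CH2Cl2 would equilibrate it to the equatorial aldehyde F9, and aqueous HF in MeCN would remove the last silyl group and arrive at 25.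

**Further compounds**

F1 | step 10 | (2E,6R,8E,10E)-6,12-bis[(tert-butyldimethylsilyl)oxy]-3,7,7-trimethyldodeca-2,8,10-trienoic acid | OC(=O)/C=C(\C)CC[C@@H](O[Si](C)(C)C(C)(C)C)C(C)(C)/C=C/C=C/CO[Si](C)(C)C(C)(C)C
F2 | step 10 | (4R)-4-benzyl-3-[(2E,6R,8E,10E)-6,12-bis[(tert-butyldimethylsilyl)oxy]-3,7,7-trimethyldodeca-2,8,10-trienoyl]-1,3-oxazolidin-2-one | O=C(/C=C(\C)CC[C@@H](O[Si](C)(C)C(C)(C)C)C(C)(C)/C=C/C=C/CO[Si](C)(C)C(C)(C)C)N1[C@H](Cc2ccccc2)COC1=O
F3 | step 10 | (4R)-4-benzyl-3-{[(1R,2R,4aS,6R,8aR)-6-[(tert-butyldimethylsilyl)oxy]-2-{[(tert-butyldimethylsilyl)oxy]methyl}-5,5,8a-trimethyl-1,2,4a,5,6,7,8,8a-octahydronaphthalen-1-yl]carbonyl}-1,3-oxazolidin-2-one | O=C([C@@H]1[C@H](CO[Si](C)(C)C(C)(C)C)C=C[C@@H]2C(C)(C)[C@H](O[Si](C)(C)C(C)(C)C)CC[C@@]12C)N1[C@H](Cc2ccccc2)COC1=O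
F4 | step 10 | [(1R,2R,4aS,6R,8aR)-6-[(tert-butyldimethylsilyl)oxy]-2-{[(tert-butyldimethylsilyl)oxy]methyl}-5,5,8a-trimethyl-1,2,4a,5,6,7,8,8a-octahydronaphthalen-1-yl]methanol | OC[C@@H]1[C@H](CO[Si](C)(C)C(C)(C)C)C=C[C@@H]2C(C)(C)[C@H](O[Si](C)(C)C(C)(C)C)CC[C@@]12C
F5 | step 9 | methyl (2E,6R,8E,10E)-6,12-bis[(tert-butyldimethylsilyl)oxy]-3,7,7-trimethyldodeca-2,8,10-trienoate | COC(=O)/C=C(\C)CC[C@@H](O[Si](C)(C)C(C)(C)C)C(C)(C)/C=C/C=C/CO[Si](C)(C)C(C)(C)C
F6 | step 9 | (2E,6R,8E,10E)-6,12-bis[(tert-butyldimethylsilyl)oxy]-3,7,7-trimethyldodeca-2,8,10-trien-1-ol | OC/C=C(\C)CC[C@@H](O[Si](C)(C)C(C)(C)C)C(C)(C)/C=C/C=C/CO[Si](C)(C)C(C)(C)C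
F7 | step 16 | methyl (2Z)-5-[(1R,2R,4aS,6R,8aS)-6-[(tert-butyldimethylsilyl)oxy]-2-(hydroxymethyl)-5,5,8a-trimethyldecahydronaphthalen-1-yl]-3-methylpent-2-enoate | COC(=O)/C=C(/C)CC[C@@H]1[C@H](CO)CC[C@@H]2C(C)(C)[C@H](O[Si](C)(C)C(C)(C)C)CC[C@@]12C
F8 | step 16 | methyl (2Z)-5-[(1R,2R,4aS,6R,8aS)-6-[(tert-butyldimethylsilyl)oxy]-2-formyl-5,5,8a-trimethyldecahydronaphthalen-1-yl]-3-methylpent-2-enoate | COC(=O)/C=C(/C)CC[C@@H]1[C@H](C=O)CC[C@@H]2C(C)(C)[C@H](O[Si](C)(C)C(C)(C)C)CC[C@@]12C
F9 | step 16 | methyl (2Z)-5-[(1R,2S,4aS,6R,8aS)-6-[(tert-butyldimethylsilyl)oxy]-2-formyl-5,5,8a-trimethyldecahydronaphthalen-1-yl]-3-methylpent-2-enoate | COC(=O)/C=C(/C)CC[C@@H]1[C@@H](C=O)CC[C@@H]2C(C)(C)[C@H](O[Si](C)(C)C(C)(C)C)CC[C@@]12C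
A1 | direct plan | (4S)-2-methyl-4-[(triisopropylsilyl)oxy]cyclohex-2-en-1-one | CC1=C[C@@H](O[Si](C(C)C)(C(C)C)C(C)C)CCC1=O
A2 | direct plan | (2S,3S,4S)-3-ethenyl-2-methyl-4-[(triisopropylsilyl)oxy]-2-[(2E)-3-(trimethylsilyl)but-2-en-1-yl]cyclohexan-1-one | C=C[C@@H]1[C@@H](O[Si](C(C)C)(C(C)C)C(C)C)CCC(=O)[C@@]1(C)C/C=C(\C)[Si](C)(C)C
A3 | direct plan | (4aS,5S,6S)-5-ethenyl-4a-methyl-6-[(triisopropylsilyl)oxy]-4,4a,5,6,7,8-hexahydronaphthalen-2(3H)-one | C=C[C@@H]1[C@@H](O[Si](C(C)C)(C(C)C)C(C)C)CCC2=CC(=O)CC[C@@]12C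
A4 | direct plan | methyl (2Z)-5-[(1S,4aS,6R,8aR)-6-acetoxy-5,5,8a-trimethyl-2-oxodecahydronaphthalen-1-yl]-3-methylpent-2-enoate | COC(=O)/C=C(/C)CC[C@@H]1C(=O)CC[C@@H]2C(C)(C)[C@H](OC(C)=O)CC[C@@]12C
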